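The earlier runs and the new flask were computed from invented constants.

Count in catalyst-minutes.

common to all: left-handed substrate 0.50 mM; right-handed substrate 0.50 mM; racemization catalyst 23 µM; added ligand 14 µM
- grey: partner 2 mM; free catalyst 62 µM; run made earlier
- green: partner 2 mM; free catalyst 82 µM; run made earlier
- dawn: partner 2.00 mM; free catalyst 75 µM; time 5.0 min
- autumn: partner 2.00 mM; free catalyst 120 µM; time 5.0 min

| run | time / min | right-handed substrate / % | left-handed substrate / % | left-handed product / % |
|---|---|---|---|---|
| grey | 0.333 | 39.1 | 33.6 | 17.1 |
| grey | 0.667 | 30.9 | 21.5 | 28.2 |
| grey | 1.00 | 25.5 | 15.5 | 33.9 |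
| grey | 1.33 | 21.4 | 11.5 | 38.9 |
| grey | 2.00 | 15.8 | 5.9 | 43.5 |
| grey | 2.50 | 11.1 | 3.8 | 46.0 |
| green | 0.200 | 41.1 | 36.2 | 14.3 |
| green | 0.333 | 36.3 | 29.1 | 21.3 |
| green | 0.500 | 31.4 | 21.9 | 27.9 |
| green | 0.667 | 26.9 | 17.7 | 32.4 |
| green | 1.00 | 21.3 | 12.5 | 39.8 |
| green | 1.50 | 15.0 | 6.0 | 43.8 |
| green | 2.50 | 7.3 | 2.1 | 48.5 |

(each reading ± 0.5 percentage points)

- free catalyst is single-handed; left-handed substrate and right-handed substrate are mirror images of each other, charged as a racemate, each of them at the stated concentration
- reactions considered so far: partner + free catalyst + left-handed substrate -> free catalyst + left-handed product; partner -> decomposition product; partner + free catalyst + right-handed substrate -> free catalyst + right-handed product; racemization catalyst + added ligand <-> idle complex; racemization catalyst <-> dormant form; left-handed substrate + racemization catalyst <-> right-handed substrate + racemization catalyst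
- an excess is below zero if the other one leads

1. which one finishes higher in excess of right-handed substrate over left-handed substrate among what is left of the two ("neither" within 2 percentage points) (dawn / autumn / neither)
2. excess of right-handed substrate over left-handed substrate among what is left of the two at the end, dawn
3. excess of right-handed substrate over left-handed substrate among what is left of the two at the end, autumn

The ladder starts in the grey run, where the left-handed substrate at first halves in 0.581 min and the right-handed substrate in 0.939 min, a selectivity factor of 1.62 as read from one reading of each. The next rung is the ratio of right-handed to left-handed substrate, which doubles every 1.52 min, slower than either substrate halves. Racemization does not show above the scatter of 0.5 percentage points in the grey run, where at 2.50 min the flask holds 46.0% of left-handed product against 46.2% of left-handed substrate lost.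

The clock for both runs is the dose, c(free catalyst) multiplied by time, which reaches 375 µM·min in dawn and 600 µM·min in autumn. At doses of 124 µM·min and 123 µM·min, the grey and green runs read 15.8% and 15.0% of right-handed substrate, and 5.9% and 6.0% of left-handed substrate.

Late in the grey run one doubling of the ratio costs 112 µM·min, at a mean c(partner) of 1.28 mM. My own reckoning takes the separation as proportional to partner, which falls towards 1.00 mM, so a doubling then costs 144 µM·min. Starting from the last grey reading, and leaving racemization uncounted, this gives 3.08 doublings and an excess of 78.8% for dawn, and 4.64 doublings and 92.3% for autumn.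

The forecast stands lower than this reckoning, at 72% and 86%, and names autumn: “More catalyst gives more resolution, so autumn finishes higher.”

The simulation gives 71.5% and 85.4%, so autumn leads, and the forecast holds, while my count ran ahead by 0.491 and 0.973 doublings.

    partner + free catalyst + left-handed substrate → free catalyst + left-handed product (k = 1.90 × 10⁵ M⁻² s⁻¹)
    partner → decomposition product (k = 1.30 × 10⁻⁴ s⁻¹)
    partner + free catalyst + right-handed substrate → free catalyst + right-handed product (k = 1.10 × 10⁵ M⁻² s⁻¹)
    racemization catalyst + added ligand ⇌ idle complex (K = 2.60 × 10⁵ M⁻¹, k = 33000 M⁻¹ s⁻¹)
    racemization catalyst ⇌ dormant form (K = 15.0, k = 0.750 s⁻¹)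
    left-handed substrate + racemization catalyst ⇌ right-handed substrate + racemization catalyst, rate k6*[racemization catalyst]*[left-handed substrate] forward; the back reaction follows from the equilibrium constant (k = 330 M⁻¹ s⁻¹)

Dawn has 71.0% of the substrates reacted by 1.25 min, and at 2.50 min it holds 9.13% of right-handed and 2.95% of left-handed substrate. The couplings then take these remainders down to 2.45% and 0.407% by 5.00 min, with partner at 49.1% of its charge, while 5.33% of the racemization catalyst stays free beside 80.0% dormant form and 14.7% idle complex. Autumn's figure moves by 5 points at 1.81 mM of partner or 99.4 µM of free catalyst.

Dawn read at 2.0 min has a dose of 150 µM·min, above the 123 µM·min of the green reading at 1.50 min and just below the 155 µM·min of the last grey reading, whose scattered readings give excesses of 42.9% and 49.0%, so the dose places dawn's excess at that time near these figures, as an estimate and not a bound. The computed value is 44.6%, beside 45.0% for the grey run at its last reading without the scatter.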